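**Plan**
- Cuts, in retrosynthetic order: the epoxide oxygen (back to C8=C9), the two acyl groups, the carbinol hydrogens at C2 and C6 (back to ketones), C1–C10 of the seven-membered ring, the C7 methylene, C5–C6, and C4–isopropyl.
- Enabling feature: in the seven-membered ring (C1, C5–C10) the oxygenated C6, the C8–C9 epoxide (a masked alkene) and the quaternary C1 are spaced as in a 1,4-cycloheptadiene, C5=C6(O)–C7–C8=C9–C10–C1. A 1-siloxy-cis-1,2-dialkenylcyclopropane (ring C6–C7–C8) gives exactly this pattern on Cope rearrangement.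
- Forward order: the five-membered ring comes from 3-methylcyclopentenone. Isopropyl (C4) and the tigloyl chain (C5–C6) are attached, the three-membered ring is closed on the C6=C8 enol ether, its expansion gives the seven-membered ring, and the oxirane is closed last.
- Stereochemistry, part 1: a lipase resolution fixes C2 (β oxygen). C2 steers the isopropyl addition (C4). The 4β-OH directs the carbenoid (C6 and C8 of the cyclopropane), and the boat transition state passes that configuration on to C1.
- Stereochemistry, part 2: C5 is set by equilibration to the trans fusion. The 4β-OH delivers hydride to C6 and, after oxidation at C2, to C2 (net inversion to 2α). The axial C1 methyl sends the peracid to the α face of C8=C9.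

Key step: step 11

Remark: daucane numbering is applied to every intermediate (C1 quaternary fusion carbon, C2 CH–O, C3 CH2, C4 isopropyl carbinol, C5 fusion CH, C6 CH–O, C7 CH2, C8 methyl-bearing carbon, C9, C10 CH2 next to C1) and β means the face of the C1 methyl group of the target; the lipase is assumed to keep its usual preference for the R alcohol with the 3-methyl substrate.

Step 1
Reactants: 1 3-methylcyclopent-2-en-1-one
Product: 2 rac-4-bromo-3-methylcyclopent-2-en-1-one
Conditions: NBS, AIBN (cat.), PhCF3, reflux
Reagents that add atoms: N-bromosuccinimide, O=C1CCC(=O)N1Br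
Why: Wohl–Ziegler radical bromination takes the secondary ring allylic hydrogen at C4 rather than a primary methyl hydrogen, the site selectivity known for 2-alkyl-3-methylcyclopentenones, and the racemic outcome is acceptable because step 3 resolves it.

Step 2
Reactants: 2 rac-4-bromo-3-methylcyclopent-2-en-1-one
Product: 3 rac-4-hydroxy-3-methylcyclopent-2-en-1-one
Conditions: CaCO3, H2O–1,4-dioxane, 80 °C
Reagents that add atoms: water, O
Why: Carbonate-buffered solvolysis (nucleophilic substitution of an allylic bromide by water) neutralises HBr as it forms and avoids the strong base that would dehydrate or isomerise the 4-hydroxy enone.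

Step 3
Reactants: 3 rac-4-hydroxy-3-methylcyclopent-2-en-1-one
Product: 4 (S)-4-hydroxy-3-methylcyclopent-2-en-1-one
Conditions: Amano lipase PS, vinyl acetate, MTBE, 30 °C, stopped just past half conversion; chromatographic separation from the acetate
Reagents that add atoms: none
Why: Lipase-catalysed kinetic resolution by irreversible transesterification acylates the R enantiomer of 4-hydroxycyclopentenones faster, so a reaction taken just past half conversion leaves the S alcohol, whose carbinol carbon becomes C2 with a β oxygen and is the only external source of chirality in the route.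

Step 4
Reactants: 4 (S)-4-hydroxy-3-methylcyclopent-2-en-1-one
Product: 5 (S)-4-(tert-butyldimethylsilyloxy)-3-methylcyclopent-2-en-1-one
Conditions: TBSCl, imidazole, DMF, 0 °C → rt
Reagents that add atoms: tert-butyldimethylsilyl chloride, CC(C)(C)[Si](C)(C)Cl
Why: Imidazole-promoted silylation of a secondary alcohol is routine for 4-hydroxycyclopentenones, and the TBS ether serves as the steric shield in steps 6 and 11 while tolerating organometallics, carbenoid and heat.

Step 5
Reactants: 5 (S)-4-(tert-butyldimethylsilyloxy)-3-methylcyclopent-2-en-1-one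
Product: 7 (S)-2-bromo-4-(tert-butyldimethylsilyloxy)-3-methylcyclopent-2-en-1-one, via dibromoketone 6 (not isolated)
Conditions: Br2, CH2Cl2, 0 °C; then Et3N, 0 °C
Reagents that add atoms: bromine, BrBr
Why: Bromine addition followed by amine-induced E1cB loss of HBr is the standard α-bromination of β-substituted cyclopentenones, where iodine–pyridine methods that need conjugate addition to the β carbon are slow, and the vinyl bromide, unlike an iodide, resists halogen–magnesium exchange with isopropylmagnesium chloride in step 6.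

Step 6
Reactants: 7 (S)-2-bromo-4-(tert-butyldimethylsilyloxy)-3-methylcyclopent-2-en-1-one; 8 isopropylmagnesium chloride
Product: 9 (1S,4S)-2-bromo-4-(tert-butyldimethylsilyloxy)-3-methyl-1-(propan-2-yl)cyclopent-2-en-1-ol (2β-OTBS and 4β-OH cis)
Conditions: CeCl3 (dried), THF, −78 → −40 °C
Reagents that add atoms: none
Why: Organocerium 1,2-addition suppresses enolisation, β-hydride reduction and conjugate addition, and the bulky nucleophile approaches the flat enone anti to the C2 silyloxy group, so that C4 is formed with isopropyl α and OH β.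

Step 7
Reactants: 9 (1S,4S)-2-bromo-4-(tert-butyldimethylsilyloxy)-3-methyl-1-(propan-2-yl)cyclopent-2-en-1-ol; 10 (E)-2-methylbut-2-enal (tiglic aldehyde)
Product: 12 (1S,4S)-4-(tert-butyldimethylsilyloxy)-2-[(E)-1-hydroxy-2-methylbut-2-enyl]-3-methyl-1-(propan-2-yl)cyclopent-2-en-1-ol (both C6 epimers), via dilithiated cyclopentenol 11 (not isolated)
Conditions: t-BuLi (3.1 equiv), THF, −78 °C; then 10, −78 °C
Reagents that add atoms: none
Why: One equivalent of t-BuLi deprotonates the alcohol and two effect bromine–lithium exchange, the alkoxide-bearing cyclopentenyllithium cannot β-eliminate inside a five-membered ring and adds 1,2 to the unhindered aldehyde (chosen over an amide because the nucleophile is flanked on both sides), and the C6 carbinol mixture is of no consequence because step 8 removes that centre.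

Step 8
Reactants: 12 (1S,4S)-4-(tert-butyldimethylsilyloxy)-2-[(E)-1-hydroxy-2-methylbut-2-enyl]-3-methyl-1-(propan-2-yl)cyclopent-2-en-1-ol
Product: 13 (E)-1-[(3S,5S)-3-(tert-butyldimethylsilyloxy)-5-hydroxy-2-methyl-5-(propan-2-yl)cyclopent-1-enyl]-2-methylbut-2-en-1-one
Conditions: MnO2, CH2Cl2, rt
Reagents that add atoms: none
Why: MnO2 oxidation is specific for the secondary bis-allylic alcohol, leaves the tertiary alcohol alone and is neutral, which keeps the divinyl ketone from Nazarov cyclisation and the tertiary allylic alcohol from ionising.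

Step 9
Reactants: 13 (E)-1-[(3S,5S)-3-(tert-butyldimethylsilyloxy)-5-hydroxy-2-methyl-5-(propan-2-yl)cyclopent-1-enyl]-2-methylbut-2-en-1-one
Product: 15 (1S,4S)-4-(tert-butyldimethylsilyloxy)-2-[(1E)-1-(tert-butyldimethylsilyloxy)-2-methylbuta-1,3-dienyl]-3-methyl-1-(propan-2-yl)cyclopent-2-en-1-ol (cyclopentenyl cis to vinyl across C6=C8), via dilithium dienolate 14 (not isolated)
Conditions: LiN(iPr)2 (2.3 equiv), THF–DMPU, −78 °C (13 added to the base); TBSCl (1.1 equiv), −78 → −20 °C; pH 7 buffer; product kept cold and used at once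
Reagents that add atoms: tert-butyldimethylsilyl chloride, CC(C)(C)[Si](C)(C)Cl
Why: In this extended-enolate formation and O-silylation the tetrasubstituted cyclopentene is twisted out of conjugation with the carbonyl so that only the tigloyl γ-methyl (C10) is vinylogously acidic, deprotonation from the favoured s-trans enone conformer puts O6 cis to the C8 methyl and C5 cis to the new vinyl group (E-dienol ether), and the hindered tertiary lithium alkoxide is inert to TBSCl at low temperature and returns as the free 4β-OH on work-up.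

Step 10
Reactants: 15 (1S,4S)-4-(tert-butyldimethylsilyloxy)-2-[(1E)-1-(tert-butyldimethylsilyloxy)-2-methylbuta-1,3-dienyl]-3-methyl-1-(propan-2-yl)cyclopent-2-en-1-ol
Product: 17 (1S,4S)-4-(tert-butyldimethylsilyloxy)-2-[(1R,2S)-1-(tert-butyldimethylsilyloxy)-2-ethenyl-2-methylcyclopropyl]-3-methyl-1-(propan-2-yl)cyclopent-2-en-1-ol (cyclopentenyl cis to vinyl on the cyclopropane), via ethylzinc alkoxide 16 (not isolated)
Conditions: Et2Zn (1.1 equiv), CH2Cl2, −20 °C; then Et2Zn, CH2I2 (1.5 equiv each), −20 → 0 °C; aq NaHCO3
Reagents that add atoms: diiodomethane, ICI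
Why: In this hydroxyl-directed Simmons–Smith reaction (Furukawa reagent) the silyl enol ether C6=C8 is the most nucleophilic of the three alkenes, syn addition keeps cyclopentenyl and vinyl cis, and in the favoured twisted conformer (C8 on the β side of the cyclopentene plane next to the oxygen on C4, OTBS on the α side) the zinc alkoxide hands CH2 to the face of C6=C8 that looks toward C4, which sets C6 as R and C8 as S.

Step 11
Reactants: 17 (1S,4S)-4-(tert-butyldimethylsilyloxy)-2-[(1R,2S)-1-(tert-butyldimethylsilyloxy)-2-ethenyl-2-methylcyclopropyl]-3-methyl-1-(propan-2-yl)cyclopent-2-en-1-ol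
Product: 18 2β,6-bis(tert-butyldimethylsilyloxy)dauca-5,8-dien-4β-ol (bicyclo[5.3.0]decadiene with C5=C6 silyl enol ether, C8=C9 alkene and β methyl on C1)
Conditions: toluene (0.01 M, degassed), BHT (trace), base-washed sealed tube, 110 °C
Reagents that add atoms: none
Why: The reaction is a concerted [3,3]-sigmatropic shift (divinylcyclopropane–cycloheptadiene Cope rearrangement) through the endo boat in which C5=C1 and C9=C10 both lie over the three-membered ring: C1–C10 forms as C6–C8 breaks and the π bonds move to C5=C6 and C8=C9. Its closest relatives are the thermal rearrangements of 1-siloxy-cis-divinylcyclopropanes and of 2-vinylcyclopropyl-substituted cycloalkenes that generate angular methyl groups; because the methyl group on the reacting terminus C1 is pressed against the C7 methylene in the boat, hot toluene is planned instead of room temperature, while ring strain, the donor siloxy group on C6 and the eclipsed OTBS/CH3 pair weaken C6–C8. The seven-membered ring is closed by ring expansion of the cyclopropane (C6–C7–C8 plus the four alkene carbons), so no end-to-end cyclisation is involved and both ring alkenes are necessarily Z. C1, the only new stereocentre, is set by chirality transfer: with the (1R,2S)-cyclopropane of 17 only the rotamer about C5–C6 that turns the α face of C1 toward C10 can reach the boat, which puts C10 α and the methyl β, and this is also the face anti to the 2β-OTBS and 4β-OH groups. The step needs periselectivity over C6–C8 homolysis (stereomutation, vinylcyclopropane–cyclopentene shift) and over a homodienyl 1,5-hydrogen shift, and the substrate secures it by the cis relation of the two alkenyl groups fixed in steps 9 and 10 and by having the C8 methyl trans to the cyclopentenyl group. Dilute, degassed, base-washed conditions protect the enol ether and the tertiary allylic alcohol.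

Step 12
Reactants: 18 2β,6-bis(tert-butyldimethylsilyloxy)dauca-5,8-dien-4β-ol
Product: 20 trans-fused 2β-(tert-butyldimethylsilyloxy)-4β-hydroxy-5α-H-dauc-8-en-6-one, via cis-fused C5 epimer 19 (not isolated)
Conditions: TBAF, AcOH (1:1, 1.1 equiv), THF, −20 → 0 °C; aqueous wash; then DBU (0.2 equiv), toluene, rt
Reagents that add atoms: none
Why: Buffered fluoride cleaves the silyl enol ether far faster than the hindered secondary TBS ether and the enol is protonated at once so that E1cB loss of the C4 hydroxyl is not triggered, and the amidine base (no alkoxide, hence no retro-aldol) then epimerises C5 to the trans-fused ketone, which is favoured because C6 lies anti to the α-isopropyl group and the 4β-OH can hydrogen-bond to the C6 carbonyl.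

Step 13
Reactants: 20 trans-fused 2β-(tert-butyldimethylsilyloxy)-4β-hydroxy-5α-H-dauc-8-en-6-one
Product: 21 2β-(tert-butyldimethylsilyloxy)dauc-8-ene-4β,6α-diol
Conditions: Me4NBH(OAc)3, MeCN–AcOH, −20 °C
Reagents that add atoms: none
Why: In the Evans–Saksena hydroxyl-directed reduction ligand exchange ties boron to the 4β oxygen and hydride passes to the β face of C6 through a chair-like six-membered transition state, giving the 1,3-anti diol with 6α-OH while alkene and silyl ether stay untouched.

Step 14
Reactants: 21 2β-(tert-butyldimethylsilyloxy)dauc-8-ene-4β,6α-diol; 22 4-methoxybenzoyl chloride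
Product: 23 2β-(tert-butyldimethylsilyloxy)-4β-hydroxydauc-8-en-6α-yl 4-methoxybenzoate
Conditions: DMAP, pyridine, 50 °C
Reagents that add atoms: none
Why: DMAP-catalysed acylation distinguishes cleanly between the secondary C6 alcohol and the tertiary C4 alcohol flanked by isopropyl, and no stereocentre is touched.

Step 15
Reactants: 23 2β-(tert-butyldimethylsilyloxy)-4β-hydroxydauc-8-en-6α-yl 4-methoxybenzoate
Product: 24 2β,4β-dihydroxydauc-8-en-6α-yl 4-methoxybenzoate
Conditions: HF·pyridine, pyridine–THF, 0 °C → rt
Reagents that add atoms: none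
Why: Fluoride-driven Si–O cleavage under weakly acidic buffered conditions removes the neopentyl TBS ether without the ester cleavage or acyl migration that basic fluoride could cause.

Step 16
Reactants: 24 2β,4β-dihydroxydauc-8-en-6α-yl 4-methoxybenzoate
Product: 25 4β-hydroxy-2-oxodauc-8-en-6α-yl 4-methoxybenzoate
Conditions: Dess–Martin periodinane, CH2Cl2, 0 °C → rt
Reagents that add atoms: none
Why: Dess–Martin oxidation converts the only secondary alcohol into the cyclopentanone without base, so the β-hydroxy ketone does not dehydrate, and the adjacent C1 is quaternary and cannot epimerise.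

Step 17
Reactants: 25 4β-hydroxy-2-oxodauc-8-en-6α-yl 4-methoxybenzoate
Product: 26 2α,4β-dihydroxydauc-8-en-6α-yl 4-methoxybenzoate
Conditions: Me4NBH(OAc)3, MeCN–AcOH, −20 → 0 °C
Reagents that add atoms: none
Why: A second Evans–Saksena reduction uses the same 4β-OH, now 1,3 to the C2 ketone within the five-membered ring, to deliver hydride to the β face against the steric bias of the angular methyl, so that the hydroxyl emerges α (trans to 4-OH) and an SN2 inversion at a neopentyl carbon is avoided.

Step 18
Reactants: 26 2α,4β-dihydroxydauc-8-en-6α-yl 4-methoxybenzoate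
Product: 27 2α-acetoxy-4β-hydroxydauc-8-en-6α-yl 4-methoxybenzoate
Conditions: Ac2O, DMAP (cat.), pyridine, rt
Reagents that add atoms: acetic anhydride, CC(=O)OC(C)=O
Why: DMAP-catalysed acetylation reaches the secondary 2α-OH only, since the tertiary C4 alcohol does not acylate under these conditions.

Step 19
Reactants: 27 2α-acetoxy-4β-hydroxydauc-8-en-6α-yl 4-methoxybenzoate
Product: 28 2α-acetoxy-8α,9α-epoxy-4β-hydroxydaucan-6α-yl 4-methoxybenzoate (CNP0317703.1)
Conditions: mCPBA, CH2Cl2, 0 °C
Reagents that add atoms: meta-chloroperoxybenzoic acid, OOC(=O)c1cccc(Cl)c1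
Why: In this Prilezhaev epoxidation of the only alkene the trans ring fusion holds the cycloheptene in a chair in which the C1 methyl is axial over the β face of C8=C9 and the anisoate is equatorial, so the peracid adds to the open α face and sets C8 and C9 together.

**Compound list**
1 | 3-methylcyclopent-2-en-1-one | CC1=CC(=O)CC1 | starting material
2 | rac-4-bromo-3-methylcyclopent-2-en-1-one | CC1=CC(=O)CC1Br | intermediate
3 | rac-4-hydroxy-3-methylcyclopent-2-en-1-one | CC1=CC(=O)CC1O | intermediate
4 | (S)-4-hydroxy-3-methylcyclopent-2-en-1-one | O=C1C=C(C)[C@@H](O)C1 | intermediate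
5 | (S)-4-(tert-butyldimethylsilyloxy)-3-methylcyclopent-2-en-1-one | O=C1C=C(C)[C@@H](O[Si](C)(C)C(C)(C)C)C1 | intermediate
6 | (4S)-2,3-dibromo-4-(tert-butyldimethylsilyloxy)-3-methylcyclopentan-1-one (bromine-bearing centres undefined) | O=C1C(Br)C(C)(Br)[C@@H](O[Si](C)(C)C(C)(C)C)C1 | intermediate
7 | (S)-2-bromo-4-(tert-butyldimethylsilyloxy)-3-methylcyclopent-2-en-1-one | O=C1C(Br)=C(C)[C@@H](O[Si](C)(C)C(C)(C)C)C1 | intermediate
8 | isopropylmagnesium chloride | CC(C)[Mg]Cl | starting material
9 | (1S,4S)-2-bromo-4-(tert-butyldimethylsilyloxy)-3-methyl-1-(propan-2-yl)cyclopent-2-en-1-ol | BrC1=C(C)[C@@H](O[Si](C)(C)C(C)(C)C)C[C@]1(O)C(C)C | intermediate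
10 | (E)-2-methylbut-2-enal (tiglic aldehyde) | C/C=C(\C)C=O | starting material
11 | lithium (1S,4S)-4-(tert-butyldimethylsilyloxy)-2-lithio-3-methyl-1-(propan-2-yl)cyclopent-2-en-1-olate | [Li]C1=C(C)[C@@H](O[Si](C)(C)C(C)(C)C)C[C@]1(O[Li])C(C)C | intermediate
12 | (1S,4S)-4-(tert-butyldimethylsilyloxy)-2-[(E)-1-hydroxy-2-methylbut-2-enyl]-3-methyl-1-(propan-2-yl)cyclopent-2-en-1-ol (C6 epimers) | C/C=C(\C)C(O)C1=C(C)[C@@H](O[Si](C)(C)C(C)(C)C)C[C@]1(O)C(C)C | intermediate
13 | (E)-1-[(3S,5S)-3-(tert-butyldimethylsilyloxy)-5-hydroxy-2-methyl-5-(propan-2-yl)cyclopent-1-enyl]-2-methylbut-2-en-1-one | C/C=C(\C)C(=O)C1=C(C)[C@@H](O[Si](C)(C)C(C)(C)C)C[C@]1(O)C(C)C | intermediate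
14 | dilithium salt of 13 (C4 alkoxide and E-configured C6 dienolate) | C=C/C(C)=C(O[Li])\C1=C(C)[C@@H](O[Si](C)(C)C(C)(C)C)C[C@]1(O[Li])C(C)C | intermediate
15 | (1S,4S)-4-(tert-butyldimethylsilyloxy)-2-[(1E)-1-(tert-butyldimethylsilyloxy)-2-methylbuta-1,3-dienyl]-3-methyl-1-(propan-2-yl)cyclopent-2-en-1-ol | C=C/C(C)=C(O[Si](C)(C)C(C)(C)C)\C1=C(C)[C@@H](O[Si](C)(C)C(C)(C)C)C[C@]1(O)C(C)C | intermediate
16 | ethylzinc C4-alkoxide of 15 | C=C/C(C)=C(O[Si](C)(C)C(C)(C)C)\C1=C(C)[C@@H](O[Si](C)(C)C(C)(C)C)C[C@]1(O[Zn]CC)C(C)C | intermediate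
17 | (1S,4S)-4-(tert-butyldimethylsilyloxy)-2-[(1R,2S)-1-(tert-butyldimethylsilyloxy)-2-ethenyl-2-methylcyclopropyl]-3-methyl-1-(propan-2-yl)cyclopent-2-en-1-ol | C=C[C@]1(C)C[C@]1(O[Si](C)(C)C(C)(C)C)C1=C(C)[C@@H](O[Si](C)(C)C(C)(C)C)C[C@]1(O)C(C)C | intermediate
18 | 2β,6-bis(tert-butyldimethylsilyloxy)dauca-5,8-dien-4β-ol | CC(C)(C)[Si](C)(C)OC1CC(C)=CC[C@]2(C)[C@@H](O[Si](C)(C)C(C)(C)C)C[C@](O)(C(C)C)C=12 | intermediate
19 | cis-fused (5β-H) epimer of 20 | O=C1CC(C)=CC[C@]2(C)[C@@H](O[Si](C)(C)C(C)(C)C)C[C@](O)(C(C)C)[C@H]12 | intermediate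
20 | trans-fused 2β-(tert-butyldimethylsilyloxy)-4β-hydroxy-5α-H-dauc-8-en-6-one | O=C1CC(C)=CC[C@]2(C)[C@@H](O[Si](C)(C)C(C)(C)C)C[C@](O)(C(C)C)[C@@H]12 | intermediate
21 | 2β-(tert-butyldimethylsilyloxy)dauc-8-ene-4β,6α-diol | O[C@@H]1CC(C)=CC[C@]2(C)[C@@H](O[Si](C)(C)C(C)(C)C)C[C@](O)(C(C)C)[C@@H]12 | intermediate
22 | 4-methoxybenzoyl chloride | COc1ccc(C(=O)Cl)cc1 | starting material
23 | 2β-(tert-butyldimethylsilyloxy)-4β-hydroxydauc-8-en-6α-yl 4-methoxybenzoate | COc1ccc(C(=O)O[C@@H]2CC(C)=CC[C@]3(C)[C@@H](O[Si](C)(C)C(C)(C)C)C[C@](O)(C(C)C)[C@@H]23)cc1 | intermediate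
24 | 2β,4β-dihydroxydauc-8-en-6α-yl 4-methoxybenzoate | COc1ccc(C(=O)O[C@@H]2CC(C)=CC[C@]3(C)[C@@H](O)C[C@](O)(C(C)C)[C@@H]23)cc1 | intermediate
25 | 4β-hydroxy-2-oxodauc-8-en-6α-yl 4-methoxybenzoate | COc1ccc(C(=O)O[C@@H]2CC(C)=CC[C@]3(C)C(=O)C[C@](O)(C(C)C)[C@@H]23)cc1 | intermediate
26 | 2α,4β-dihydroxydauc-8-en-6α-yl 4-methoxybenzoate | COc1ccc(C(=O)O[C@@H]2CC(C)=CC[C@]3(C)[C@H](O)C[C@](O)(C(C)C)[C@@H]23)cc1 | intermediate
27 | 2α-acetoxy-4β-hydroxydauc-8-en-6α-yl 4-methoxybenzoate | COc1ccc(C(=O)O[C@@H]2CC(C)=CC[C@]3(C)[C@H](OC(C)=O)C[C@](O)(C(C)C)[C@@H]23)cc1 | intermediate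
28 | 2α-acetoxy-8α,9α-epoxy-4β-hydroxydaucan-6α-yl 4-methoxybenzoate (CNP0317703.1) | COc1ccc(C(=O)O[C@@H]2C[C@]3(C)O[C@@H]3C[C@]3(C)[C@H](OC(C)=O)C[C@](O)(C(C)C)[C@@H]23)cc1 | target

Total step count: 19. Longest linear sequence: 19 steps (1 → 28); compounds 8, 10 and 22 are bought.

**Steps most likely to fail**

(a) Step 10. A hindered, tertiary, homoallylic zinc alkoxide is only a modest director, so methylene delivery to C6=C8 may show poor facial selectivity.
- The fallback sets out from 15 and comes back at 18. It moves the stereochemical burden from the cyclopropanation to the rearrangement.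
- Compound 15 is cyclopropanated without reliance on direction (Et2Zn, CH2I2, Et2O). This gives 17 together with the ring-inverted cis-cyclopropane F1.
- The unseparated mixture is heated in mesitylene at about 160 °C. At that temperature the C6–C8 bond, flanked by a siloxy group, a methyl group and two alkenyl groups, opens reversibly to a bis-allylic diradical. This is the process that allows trans-divinylcyclopropanes to serve as Cope substrates.
- F1 is thereby drained through the trans C8 epimer F2 and the trans C6 epimer F3 into 17.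
- The boat that would join C10 to the β face of C1 runs into the neighbouring 2β-OTBS group, so the material should leave through the α-face boat to 18.

(b) Step 11. Compression between the C1 methyl and the C7 methylene in the boat may slow the rearrangement until bond homolysis and loss of chirality transfer take over.
- The fallback sets out from 13 and comes back at 20. It keeps the same bond changes but accelerates them by charge.
- Compound 13 is enolised as in step 9 and trapped with TMSCl to give the trimethylsilyl dienol ether F4.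
- F4 is cyclopropanated as in step 10 to the trimethylsiloxycyclopropane F5.
- K2CO3 in MeOH at 0 °C frees the cyclopropanol F6 while the C2 TBS ether stays.
- KN(SiMe3)2 (2.2 equiv) and 18-crown-6 in THF from −78 °C deprotonate F6. With the oxido group on C6 of the breaking bond, this is an anionic oxy-Cope rearrangement of a cis-dialkenylcyclopropanolate, the fast step of Brook-rearrangement-mediated [3+4] annulations.
- The resulting dipotassium enolate F7 is quenched with AcOH and equilibrated with DBU as in step 12 to give 20.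

(c) Step 9. Four things may go wrong: proton removal at the wrong site (C1 methyl or C2–H), conjugate addition of the C4 alkoxide to the enone, silylation at O4, or formation of the wrong enol ether geometry.
- The fallback sets out from 13 and comes back at 15. It replaces the dianion by soft enolisation of an O4-masked ketone.
- TMSOTf and 2,6-lutidine give the O4-trimethylsilyl dienone F8.
- TBSOTf and Et3N in CH2Cl2 (−78 → 0 °C) silylate the carbonyl oxygen first. The amine then takes the γ-proton from the s-trans oxocarbenium ion, giving the O4-trimethylsilyl E-dienol ether F9.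
- K2CO3 in MeOH at 0 °C removes only the trimethylsilyl ether and returns 15 with the free directing hydroxyl.

**Further compounds**
F1 | step 10 | (1S,2R)-cyclopropane diastereomer of 17 (cis, C6 and C8 both inverted) | C=C[C@@]1(C)C[C@@]1(O[Si](C)(C)C(C)(C)C)C1=C(C)[C@@H](O[Si](C)(C)C(C)(C)C)C[C@]1(O)C(C)C
F2 | step 10 | (1R,2R)-cyclopropane diastereomer of 17 (trans, C8 inverted) | C=C[C@@]1(C)C[C@]1(O[Si](C)(C)C(C)(C)C)C1=C(C)[C@@H](O[Si](C)(C)C(C)(C)C)C[C@]1(O)C(C)C
F3 | step 10 | (1S,2S)-cyclopropane diastereomer of 17 (trans, C6 inverted) | C=C[C@]1(C)C[C@@]1(O[Si](C)(C)C(C)(C)C)C1=C(C)[C@@H](O[Si](C)(C)C(C)(C)C)C[C@]1(O)C(C)C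
F4 | step 11 | O6-trimethylsilyl analogue of 15 (E-dienol ether) | C=C/C(C)=C(O[Si](C)(C)C)\C1=C(C)[C@@H](O[Si](C)(C)C(C)(C)C)C[C@]1(O)C(C)C
F5 | step 11 | O6-trimethylsilyl analogue of 17 ((1R,2S)-cyclopropane) | C=C[C@]1(C)C[C@]1(O[Si](C)(C)C)C1=C(C)[C@@H](O[Si](C)(C)C(C)(C)C)C[C@]1(O)C(C)C
F6 | step 11 | (1R,2S)-1-cyclopentenyl-2-ethenyl-2-methylcyclopropan-1-ol (free C6 hydroxyl, otherwise as 17) | C=C[C@]1(C)C[C@]1(O)C1=C(C)[C@@H](O[Si](C)(C)C(C)(C)C)C[C@]1(O)C(C)C
F7 | step 11 | dipotassium salt (C6 enolate and C4 alkoxide) of 20 | [K]OC1CC(C)=CC[C@]2(C)[C@@H](O[Si](C)(C)C(C)(C)C)C[C@](O[K])(C(C)C)C=12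
F8 | step 9 | O4-trimethylsilyl ether of 13 | C/C=C(\C)C(=O)C1=C(C)[C@@H](O[Si](C)(C)C(C)(C)C)C[C@]1(O[Si](C)(C)C)C(C)C
F9 | step 9 | O4-trimethylsilyl ether of 15 | C=C/C(C)=C(O[Si](C)(C)C(C)(C)C)\C1=C(C)[C@@H](O[Si](C)(C)C(C)(C)C)C[C@]1(O[Si](C)(C)C)C(C)C
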